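The target is a C8-arylated epigallocatechin gallate (lower flavan, rings A and C) carrying a ring-opened second unit. Everything rests on closing ring C through the C4–C4a bond: a terminal alkyne serves as a masked α-oxo carbene, so that gold-catalysed N-oxide oxidation of the enantioenriched aryl propargyl ether 6 forges C4–C4a and the C3 carbonyl in one operation. The step exploits the C3 oxygen next to the C4 methylene and the ring A carbon C4a, ortho to O1 and activated by O5 and O7; the symmetric 3,5-dibenzyloxyphenyl ether makes both ortho carbons equivalent. Reduction, Friedel–Crafts union at C8 with a cis-epoxide, double galloylation and hydrogenolysis finish the route.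

Key step: step 3

Assumption (chemistry): the sense of induction of the copper–pybox and manganese–salen catalysts is taken from the closest model substrates; the ligand antipode used is the one that delivers (S)-6 and (2S,3R)-14.

Locants: flavan numbering for the lower unit (O1, C2, C3, C4, C4a, C5–C8, C8a); the chain carbons of the upper unit are Cα (diarylmethine), Cβ (carbinol) and Cγ (methylene).

Step 1
Reactants: 1 3,4,5-tris(benzyloxy)benzaldehyde; 2 ethynylmagnesium bromide
Product: 4 rac-1-[3,4,5-tris(benzyloxy)phenyl]prop-2-yn-1-yl acetate, via bromomagnesium alkoxide 3 (not isolated)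
Conditions: THF, 0 °C; then Ac2O, 0 °C to rt
Reagents that add atoms: acetic anhydride, CC(=O)OC(C)=O
Why: Grignard 1,2-addition followed by in situ O-acylation of the magnesium alkoxide should give the propargylic acetate in one pot; the stereocenter is left racemic because step 2 is stereoconvergent.

Step 2
Reactants: 4 rac-1-[3,4,5-tris(benzyloxy)phenyl]prop-2-yn-1-yl acetate; 5 3,5-bis(benzyloxy)phenol
Product: 6 (S)-1,3-bis(benzyloxy)-5-({1-[3,4,5-tris(benzyloxy)phenyl]prop-2-yn-1-yl}oxy)benzene
Conditions: (CuOTf)2·C6H6 (5 mol %), Ph-pybox (10 mol %), iPr2NEt, THF, −20 °C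
Reagents that add atoms: none
Why: Copper-catalysed asymmetric propargylic substitution (etherification): both enantiomers of 4 converge on one copper allenylidene, and the chiral pybox ligand should direct attack of the phenol oxygen on the γ-carbon to set the future C2 as (S) in 6.

Step 3
Reactants: 6 (S)-1,3-bis(benzyloxy)-5-({1-[3,4,5-tris(benzyloxy)phenyl]prop-2-yn-1-yl}oxy)benzene
Product: 7 (2R)-5,7-bis(benzyloxy)-2-[3,4,5-tris(benzyloxy)phenyl]chroman-3-one
Conditions: (Me4tBuXPhos)AuNTf2 (5 mol %), 2,6-dichloropyridine N-oxide (2 equiv), ClCH2CH2Cl, 0 °C to rt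
Reagents that add atoms: 2,6-dichloropyridine N-oxide, [O-][n+]1c(Cl)cccc1Cl
Why: Monovalent gold activates the terminal alkyne of 6, the N-oxide oxygen adds to the internal carbon (the future C3), and N–O cleavage leaves an α-oxo gold carbene on the terminal carbon (the future C4); an ortho carbon of ring A attacks this carbene, and rearomatisation with protodeauration should give the chroman-3-one. The closest known reaction type is the gold-catalysed oxidative cyclisation of aryl propargyl ethers to chroman-3-ones, the diazo-free counterpart of rhodium-carbenoid aromatic substitution of aryloxy diazoketones. Ring C closes in a 6-exo-trig-type Friedel–Crafts mode, the Au=C bond lying outside the new ring. No stereocenter is created: C2, set in step 2, becomes α to the new ketone and should survive because the medium stays non-acidic and the released 2,6-dichloropyridine is too weak a base to enolise it (the descriptor changes from S to R only because C3 now outranks the aryl group). The step needs chemoselectivity for N-oxide delivery over direct 6-endo-dig hydroarylation, which the bulky biaryl phosphine and excess N-oxide should secure; regioselectivity on ring A is automatic, because the two ortho carbons of the symmetric 3,5-dibenzyloxyphenyl ether are equivalent and each is activated by an ortho and a para oxygen.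

Step 4
Reactants: 7 (2R)-5,7-bis(benzyloxy)-2-[3,4,5-tris(benzyloxy)phenyl]chroman-3-one
Product: 8 (2R,3R)-5,7-bis(benzyloxy)-2-[3,4,5-tris(benzyloxy)phenyl]chroman-3-ol
Conditions: L-Selectride (LiBH(s-Bu)3), THF, −78 °C; then H2O
Reagents that add atoms: none
Why: Diastereoselective ketone reduction with a bulky hydride: attack on C3 anti to the pseudo-equatorial C2 aryl group should give the 2,3-cis (3R) alcohol, as is established for benzylated flavan-3-ones, at a temperature that leaves the enolisable C2 untouched.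

Step 5
Reactants: 1 3,4,5-tris(benzyloxy)benzaldehyde; 9 vinylmagnesium bromide
Product: 10 rac-1-[3,4,5-tris(benzyloxy)phenyl]prop-2-en-1-ol
Conditions: THF, −78 to 0 °C; then H2O
Reagents that add atoms: none
Why: Grignard 1,2-addition should give the allylic alcohol, whose stereocenter is erased on ionisation in step 6.

Step 6
Reactants: 10 rac-1-[3,4,5-tris(benzyloxy)phenyl]prop-2-en-1-ol; 11 1,3,5-tris(benzyloxy)benzene
Product: 12 (E)-1,3,5-tris(benzyloxy)-2-{3-[3,4,5-tris(benzyloxy)phenyl]prop-2-en-1-yl}benzene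
Conditions: Bi(OTf)3 (5 mol %), 11 (2 equiv), 4 Å MS, CH2Cl2, 0 °C
Reagents that add atoms: none
Why: Dehydrative Friedel–Crafts allylation through the aryl-stabilised allyl cation: the hindered, threefold-symmetric arene 11 should attack the unsubstituted terminus, giving the conjugated (E)-styrene.

Step 7
Reactants: 12 (E)-1,3,5-tris(benzyloxy)-2-{3-[3,4,5-tris(benzyloxy)phenyl]prop-2-en-1-yl}benzene
Product: 13 (Z)-1,3,5-tris(benzyloxy)-2-{3-[3,4,5-tris(benzyloxy)phenyl]prop-2-en-1-yl}benzene
Conditions: Ir(ppy)3 (1 mol %), blue LEDs, degassed THF, rt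
Reagents that add atoms: none
Why: Photocatalytic contra-thermodynamic E-to-Z isomerisation by triplet energy transfer: the planar E-styrene is sensitised selectively, while the twisted Z-isomer, of higher triplet energy, should accumulate.

Step 8
Reactants: 13 (Z)-1,3,5-tris(benzyloxy)-2-{3-[3,4,5-tris(benzyloxy)phenyl]prop-2-en-1-yl}benzene
Product: 14 (2S,3R)-2-[3,4,5-tris(benzyloxy)phenyl]-3-[2,4,6-tris(benzyloxy)benzyl]oxirane
Conditions: (S,S)-(salen)MnCl (Jacobsen catalyst, 5 mol %), mCPBA, NMO, CH2Cl2, −78 °C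
Reagents that add atoms: mCPBA, OOC(=O)c1cccc(Cl)c1
Why: Jacobsen–Katsuki epoxidation, best suited to cis-β-alkylstyrenes: the chiral oxo complex of manganese should deliver oxygen to one enantioface, setting Cβ as (R) and the benzylic carbon as (S) in the cis-epoxide, while residual E-alkene is a poor substrate and stays behind.

Step 9
Reactants: 8 (2R,3R)-5,7-bis(benzyloxy)-2-[3,4,5-tris(benzyloxy)phenyl]chroman-3-ol; 14 (2S,3R)-2-[3,4,5-tris(benzyloxy)phenyl]-3-[2,4,6-tris(benzyloxy)benzyl]oxirane
Product: 15 (2R,3R)-5,7-bis(benzyloxy)-8-{(1S,2R)-2-hydroxy-1-[3,4,5-tris(benzyloxy)phenyl]-3-[2,4,6-tris(benzyloxy)phenyl]propyl}-2-[3,4,5-tris(benzyloxy)phenyl]chroman-3-ol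
Conditions: 8 (2 equiv), (CF3)2CHOH–CH2Cl2 (1:3), 0 °C to rt
Reagents that add atoms: none
Why: Friedel–Crafts alkylation of an electron-rich arene by an aryl epoxide under hydrogen-bond activation: C8 of ring A (flanked by O1 and one benzyloxy group, less hindered than C6) should open the epoxide at its benzylic carbon with inversion, setting Cα as (S), and an ion-pair pathway would converge on the same configuration because allylic 1,3-strain directs attack anti to the CγH2Ar group.

Step 10
Reactants: 15 the diol of step 9; 16 3,4,5-tris(benzyloxy)benzoyl chloride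
Product: 17 heptadeca-O-benzyl target, the bis[3,4,5-tris(benzyloxy)benzoate] of 15 at O3 and at the Cβ oxygen
Conditions: 16 (3 equiv), DMAP, Et3N, CH2Cl2, rt
Reagents that add atoms: none
Why: DMAP-catalysed acylation (nucleophilic catalysis) of both secondary alcohols should install the two protected galloyl esters in one operation without touching a stereocenter.

Step 11
Reactants: 17 heptadeca-O-benzyl target
Product: 18 CNP0155034.1
Conditions: H2 (1 atm), Pd(OH)2/C, THF–MeOH, rt
Reagents that add atoms: none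
Why: Catalytic hydrogenolysis should cleave all seventeen benzyl ethers, while the gallate esters, the triarylmethine C–H and the C2–O1 ether of the flavan are expected to survive, as in hydrogenolytic end-games of gallocatechin gallates.

Compound list
1 | 3,4,5-tris(benzyloxy)benzaldehyde | O=Cc1cc(OCc2ccccc2)c(OCc2ccccc2)c(OCc2ccccc2)c1 | starting material
2 | ethynylmagnesium bromide | C#C[Mg]Br | starting material
3 | bromomagnesium 1-[3,4,5-tris(benzyloxy)phenyl]prop-2-yn-1-olate (racemic, not isolated) | C#CC(O[Mg]Br)c1cc(OCc2ccccc2)c(OCc2ccccc2)c(OCc2ccccc2)c1 | intermediate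
4 | rac-1-[3,4,5-tris(benzyloxy)phenyl]prop-2-yn-1-yl acetate | C#CC(OC(C)=O)c1cc(OCc2ccccc2)c(OCc2ccccc2)c(OCc2ccccc2)c1 | intermediate
5 | 3,5-bis(benzyloxy)phenol | Oc1cc(OCc2ccccc2)cc(OCc2ccccc2)c1 | starting material
6 | (S)-1,3-bis(benzyloxy)-5-({1-[3,4,5-tris(benzyloxy)phenyl]prop-2-yn-1-yl}oxy)benzene | C#C[C@H](Oc1cc(OCc2ccccc2)cc(OCc2ccccc2)c1)c1cc(OCc2ccccc2)c(OCc2ccccc2)c(OCc2ccccc2)c1 | intermediate
7 | (2R)-5,7-bis(benzyloxy)-2-[3,4,5-tris(benzyloxy)phenyl]chroman-3-one | O=C1Cc2c(OCc3ccccc3)cc(OCc3ccccc3)cc2O[C@@H]1c1cc(OCc2ccccc2)c(OCc2ccccc2)c(OCc2ccccc2)c1 | intermediate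
8 | (2R,3R)-5,7-bis(benzyloxy)-2-[3,4,5-tris(benzyloxy)phenyl]chroman-3-ol (penta-O-benzyl-epigallocatechin) | O[C@@H]1Cc2c(OCc3ccccc3)cc(OCc3ccccc3)cc2O[C@@H]1c1cc(OCc2ccccc2)c(OCc2ccccc2)c(OCc2ccccc2)c1 | intermediate
9 | vinylmagnesium bromide | C=C[Mg]Br | starting material
10 | rac-1-[3,4,5-tris(benzyloxy)phenyl]prop-2-en-1-ol | C=CC(O)c1cc(OCc2ccccc2)c(OCc2ccccc2)c(OCc2ccccc2)c1 | intermediate
11 | 1,3,5-tris(benzyloxy)benzene | c1c(OCc2ccccc2)cc(OCc2ccccc2)cc1OCc1ccccc1 | starting material
12 | (E)-1,3,5-tris(benzyloxy)-2-{3-[3,4,5-tris(benzyloxy)phenyl]prop-2-en-1-yl}benzene | C(/C=C/c1cc(OCc2ccccc2)c(OCc2ccccc2)c(OCc2ccccc2)c1)c1c(OCc2ccccc2)cc(OCc2ccccc2)cc1OCc1ccccc1 | intermediate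
13 | (Z)-1,3,5-tris(benzyloxy)-2-{3-[3,4,5-tris(benzyloxy)phenyl]prop-2-en-1-yl}benzene | C(/C=C\c1cc(OCc2ccccc2)c(OCc2ccccc2)c(OCc2ccccc2)c1)c1c(OCc2ccccc2)cc(OCc2ccccc2)cc1OCc1ccccc1 | intermediate
14 | (2S,3R)-2-[3,4,5-tris(benzyloxy)phenyl]-3-[2,4,6-tris(benzyloxy)benzyl]oxirane (cis) | C([C@H]1O[C@H]1c1cc(OCc2ccccc2)c(OCc2ccccc2)c(OCc2ccccc2)c1)c1c(OCc2ccccc2)cc(OCc2ccccc2)cc1OCc1ccccc1 | intermediate
15 | (2R,3R)-5,7-bis(benzyloxy)-8-{(1S,2R)-2-hydroxy-1-[3,4,5-tris(benzyloxy)phenyl]-3-[2,4,6-tris(benzyloxy)phenyl]propyl}-2-[3,4,5-tris(benzyloxy)phenyl]chroman-3-ol | O[C@H](Cc1c(OCc3ccccc3)cc(OCc3ccccc3)cc1OCc3ccccc3)[C@@H](c1cc(OCc3ccccc3)c(OCc3ccccc3)c(OCc3ccccc3)c1)c1c(OCc3ccccc3)cc(OCc3ccccc3)c2c1O[C@H](c1cc(OCc3ccccc3)c(OCc3ccccc3)c(OCc3ccccc3)c1)[C@H](O)C2 | intermediate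
16 | 3,4,5-tris(benzyloxy)benzoyl chloride | O=C(Cl)c1cc(OCc2ccccc2)c(OCc2ccccc2)c(OCc2ccccc2)c1 | starting material
17 | heptadeca-O-benzyl target: bis[3,4,5-tris(benzyloxy)benzoate] of 15, (2R,3R) in the flavan and (1S,2R) in the side chain | O=C(O[C@H](Cc1c(OCc3ccccc3)cc(OCc3ccccc3)cc1OCc3ccccc3)[C@@H](c1cc(OCc3ccccc3)c(OCc3ccccc3)c(OCc3ccccc3)c1)c1c(OCc3ccccc3)cc(OCc3ccccc3)c2c1O[C@H](c1cc(OCc3ccccc3)c(OCc3ccccc3)c(OCc3ccccc3)c1)[C@H](OC(=O)c1cc(OCc3ccccc3)c(OCc3ccccc3)c(OCc3ccccc3)c1)C2)c1cc(OCc3ccccc3)c(OCc3ccccc3)c(OCc3ccccc3)c1 | intermediate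
18 | CNP0155034.1 | O=C(O[C@H](Cc1c(O)cc(O)cc1O)[C@@H](c1cc(O)c(O)c(O)c1)c1c(O)cc(O)c2c1O[C@H](c1cc(O)c(O)c(O)c1)[C@H](OC(=O)c1cc(O)c(O)c(O)c1)C2)c1cc(O)c(O)c(O)c1 | target

Total step count: 11. Longest linear sequence: 7 steps (steps 1–4, then 9–11); steps 5–8 form the second branch.

Steps most likely to fail

Step 3. Direct 6-endo-dig hydroarylation by the very electron-rich ring A may outrun N-oxide delivery, and the new ketone may enolise and erode C2. Fallback, setting out from 6 and returning at 7: hydroarylation is accepted deliberately. (Ph3P)AuNTf2 in CH2Cl2 without oxidant should close the same C4–C4a bond to give (2S)-5,7-bis(benzyloxy)-2-[3,4,5-tris(benzyloxy)phenyl]-2H-chromene F1, handled cold and in the dark. Hydroboration–oxidation (BH3·THF; then NaOH, H2O2), with boron adding to C3 anti to the C2 aryl group, should give (2R,3S)-5,7-bis(benzyloxy)-2-[3,4,5-tris(benzyloxy)phenyl]chroman-3-ol F2. Dess–Martin oxidation then returns to the route at 7.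

Step 9. Attack may spread between C8 and C6, the free C3 hydroxyl may O-alkylate, the epoxide may rearrange to a ketone (Meinwald), or configuration at Cα may leak. Fallback, setting out from 8 and returning at 15: the ring A nucleophile is turned into an organometallic. NBS in CH2Cl2 at −78 °C should brominate C8 selectively to give (2R,3R)-5,7-bis(benzyloxy)-8-bromo-2-[3,4,5-tris(benzyloxy)phenyl]chroman-3-ol F3. n-BuLi (2.1 equiv, THF, −78 °C; alkoxide formation, then bromine–lithium exchange) followed by 14 and BF3·OEt2 should open the epoxide at its benzylic carbon with inversion, the position of the metal fixing the regiochemistry; aqueous work-up returns to the route at 15.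

Step 2. C-propargylation of the electron-rich phenol may compete with O-alkylation, and facial control by the ligand may be poor. Fallback, setting out from 1 and returning at 6: the stereocenter is set by carbonyl addition and transferred by inversion. ProPhenol/Me2Zn-mediated enantioselective addition of trimethylsilylacetylene should give (S)-1-[3,4,5-tris(benzyloxy)phenyl]-3-(trimethylsilyl)prop-2-yn-1-ol F4. A Mitsunobu reaction with 5 (PPh3, DIAD, toluene, −20 °C) should form the ether with inversion, (R)-{3-[3,5-bis(benzyloxy)phenoxy]-3-[3,4,5-tris(benzyloxy)phenyl]prop-1-yn-1-yl}trimethylsilane F5; the descriptor differs from that of 6 only because the silylalkynyl group outranks the aryl group. K2CO3 in MeOH removes the silyl group and returns to the route at 6.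

Further compounds
F1 | step 3 | (2S)-5,7-bis(benzyloxy)-2-[3,4,5-tris(benzyloxy)phenyl]-2H-chromene | C1=Cc2c(OCc3ccccc3)cc(OCc3ccccc3)cc2O[C@@H]1c1cc(OCc2ccccc2)c(OCc2ccccc2)c(OCc2ccccc2)c1
F2 | step 3 | (2R,3S)-5,7-bis(benzyloxy)-2-[3,4,5-tris(benzyloxy)phenyl]chroman-3-ol | O[C@H]1Cc2c(OCc3ccccc3)cc(OCc3ccccc3)cc2O[C@@H]1c1cc(OCc2ccccc2)c(OCc2ccccc2)c(OCc2ccccc2)c1
F3 | step 9 | (2R,3R)-5,7-bis(benzyloxy)-8-bromo-2-[3,4,5-tris(benzyloxy)phenyl]chroman-3-ol | O[C@@H]1Cc2c(OCc3ccccc3)cc(OCc3ccccc3)c(Br)c2O[C@@H]1c1cc(OCc2ccccc2)c(OCc2ccccc2)c(OCc2ccccc2)c1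
F4 | step 2 | (S)-1-[3,4,5-tris(benzyloxy)phenyl]-3-(trimethylsilyl)prop-2-yn-1-ol | C[Si](C)(C)C#C[C@@H](O)c1cc(OCc2ccccc2)c(OCc2ccccc2)c(OCc2ccccc2)c1
F5 | step 2 | (R)-{3-[3,5-bis(benzyloxy)phenoxy]-3-[3,4,5-tris(benzyloxy)phenyl]prop-1-yn-1-yl}trimethylsilane | C[Si](C)(C)C#C[C@H](Oc1cc(OCc2ccccc2)cc(OCc2ccccc2)c1)c1cc(OCc2ccccc2)c(OCc2ccccc2)c(OCc2ccccc2)c1
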